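## The problem

Honyucitrin 16 is a flavone (2-arylchromen-4-one): ring A carries free hydroxyls at C5 and C7, ring C is the pyranone (O1, C2=C3, C4 carbonyl), and ring B, joined at C2, carries a 4'-hydroxyl flanked by prenyl groups at C3' and C5'. There is no stereocenter, and the two trisubstituted side-chain alkenes have no geometric isomers, so the difficulties are connectivity, regiochemistry and the choice of masking groups. Ring C must close as the six-membered pyranone and not as the isomeric five-membered aurone, and both prenyl groups must sit on carbon ortho to the ring B oxygen, not on that oxygen. The fragile motif is the ortho-prenylphenol of ring B: Brønsted and Lewis acids add the phenol oxygen across the neighbouring alkene to give 2,2-dimethylchromans, hydrogen halides add to the alkenes, and hydrogenolysis would saturate them. Methyl ethers, benzyl ethers and acid-labile acetals are therefore poor masks for the three phenols, and whatever protects them should leave under mild base. The feature that invites a short synthesis is the environment of C4: a carbonyl carbon bound to C4a of a phloroglucinol-type ring and to the C3=C2–aryl unit, which becomes an aryl ynone once O1–C2 is opened. C4 can therefore come from carbon monoxide, C3 and C2 from a ring B arylacetylene, and C4a from a halogenated carbon of ring A. Because C4a lies between two equivalent oxygen-bearing carbons (C5 and C8a), either oxygen may close the ring and no regiochemical choice arises.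

## Retrosynthesis

Honyucitrin 16 is first traced to its triacetate 15. No skeletal bond is cut. Acetates are chosen because they are the common phenol masks that leave under base mild enough for the ortho-prenylphenol, so the synthesis does not end with an acid. 15 need not be isolated, since K2CO3 in methanol can be added to the flask in which it forms.

Ring C of 15 is opened at three bonds: O1–C2, C4–C3 and C4a–C4. Opening O1–C2 reveals enaminone 14 and behind it ynone 13. Cutting both bonds to C4 releases the carbonyl carbon as carbon monoxide 12 and leaves 2-iodophloroglucinol triacetate 3 and the ring B alkyne 11. Compared with the neighbouring cuts of ring C (C2=C3 by olefination, O1–C8a by aryl ether coupling, or acid cyclodehydration of a diketone), this one makes all three bonds in one flask from two arenes of similar size. No strong acid or oxidant meets the prenyl groups, and the ortho acetate of 3 is both protecting group and latent O1. The precursors are much simpler: 3 is a symmetric benzene with one halogen, 11 a benzene with one alkyne. The forward reaction must insert carbon monoxide before the alkyne couples and must close the six-membered ring; diethylamine as solvent is meant to secure the latter through 14.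

Alkyne 11 is cut at the bond between C1' of ring B and the acetylenic carbon that becomes C2. This leads through silylalkyne 10 to aryl iodide 8 and ethynyltrimethylsilane 9. The neighbouring option, one-carbon homologation of a ring B aldehyde, would require C-prenylation of a para-formylphenoxide, a poor carbon nucleophile, and a basic methanolic homologation that strips the acetate. The forward sequence needs a Sonogashira coupling and a silicon removal that both spare an aryl acetate. Triethylamine allows the first; AgNO3 catalysis in aqueous acetone is chosen for the second, in place of basic methanol or fluoride.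

Iodide 8 is the acetate of phenol 7. Phenol 7 is cut at the two bonds between ring B and the prenyl CH2 groups, one after the other: the first cut gives monoprenylphenol 6 and prenyl bromide 5, the second gives 4-iodophenol 4 and a second molecule of 5. The iodine serves twice: it blocks the para position during C-alkylation and is the handle for the alkyne. Cross-coupling of a dihalophenol with a prenylmetal reagent would be more controlled but could not keep a third, more reactive halogen for the alkynylation, and a Claisen-based detour costs several steps. The forward reaction must favour carbon over oxygen alkylation twice in the same flask and therefore consumes two equivalents of 5; water as solvent is known to steer para-substituted phenoxides towards ortho C-alkylation.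

Triacetate 3 is cut at its three ester bonds to 2-iodophloroglucinol 2, and this at the C–I bond to phloroglucinol 1. The three ring positions of 1 are equivalent, so only one monoiodide can form; the only demand is that iodination stops after one iodine. Acetylation follows at once because 2 is sensitive to air and light.

## Roads not taken

Alternative 1: The cut is C2=C3 of ring C. Ring A would be a phenacylidene triphenylphosphorane whose ortho oxygen already carries the ring B aroyl group, the ylide ester A2. On heating, the ylide carbon attacks the ester carbonyl and expels triphenylphosphine oxide, giving the tris(methoxymethyl) ether A1 of the flavone. The merits are real. The closure can only give the six-membered ring, since the ester oxygen is already O1, and it needs neither a transition metal nor a toxic gas. Ring A enters at the stable acetophenone oxidation level and not as a sensitive iodophenol. In certainty of ring closure this road is at least as good as the chosen one. Its weak points are the end and the length. A1 must lose three methoxymethyl groups under acid, the very conditions that turn the ortho-prenylphenol into a chroman. Ring B must be carried to the carboxylic acid oxidation level and activated, and the way to A2 needs a side-chain bromination on an electron-rich ring, a phosphine quaternisation and a selective mono-esterification. The chosen plan sets against the safer closure a much shorter sequence and an unmasking by base alone.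

Alternative 2: The cut is the aryl ether bond O1–C8a. The enol oxygen of the 1,3-diketone A4, which carries a 2-bromo-4,6-dimethoxyphenyl ring A, would displace bromide under CuI and K2CO3 in an intramolecular Ullmann-type coupling, giving the 5,7-dimethyl ether A3. A4 comes from a simple Claisen condensation, the catalyst is cheap, the aryl bromide is robust, and no carbon monoxide is handled; in these respects it is better than the chosen plan. For this target the end game decides against it. The C5 methyl ether of A3 can be removed with help from the neighbouring carbonyl, but the C7 methyl ether needs BBr3, AlCl3 or hot acid, and none of these spares two prenyl groups beside a phenol. The enolate chemistry that builds A4 does not tolerate acetates, and benzyl ethers would call for a hydrogenolysis that reduces the alkenes. The unsymmetrically brominated ring A of A4 also has to be made regioselectively, whereas the chosen ring A piece is symmetric.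

Alternative 3: The cut is at the two side-chain double bonds C2''=C3'': the prenyl groups are made last from allyl groups. The 3',5'-diallyl flavone triacetate A6 would undergo twofold cross-metathesis with excess 2-methylbut-2-ene under the second-generation Grubbs catalyst (H2IMes)(PCy3)Cl2Ru=CHPh to give honyucitrin triacetate A5, which is the same compound as intermediate 15. On the side-chain problem this road is better than the chosen plan. Allyl groups go onto ring B carbons by O-allylation and Claisen rearrangement with full regiocontrol, and they withstand more acid than prenyl groups while the core is built. Its weak points lie elsewhere. It says nothing about how ring C is made, so a flavone synthesis must be added. Two Claisen rounds are needed. Both arms must react completely or allyl/prenyl mixtures result, and ruthenium hydrides may move the allyl double bond into conjugation. A deacetylation still follows. The chosen plan accepts the less selective direct C-prenylation of 4, a known reaction type for para-substituted phenols, for the sake of brevity, and keeps the allyl-to-prenyl idea as the fallback for step 3.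

Key step: step 7

Remark: 15 stands for the first-formed flavone. Partial loss of its acetates to diethylamine in the first stage is expected and harmless, since the K2CO3 stage converges all acetylated flavones on 16. Enaminone 14 is drawn as the E isomer; its geometry has no bearing on the ring closure.

## Route

Step 1
Reactants: 1 phloroglucinol (benzene-1,3,5-triol)
Product: 2 2-iodobenzene-1,3,5-triol
Conditions: I2 (1 equiv), NaHCO3, THF–H2O, 0 °C, dark
Reagents that add atoms: iodine, II
Why: Electrophilic aromatic iodination of a highly activated phenol; one equivalent of iodine at 0 °C with NaHCO3 as acid scavenger should stop at monosubstitution, and the three ring positions are equivalent, so only one monoiodide can form.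

Step 2
Reactants: 2 2-iodobenzene-1,3,5-triol
Product: 3 2-iodobenzene-1,3,5-triyl triacetate
Conditions: Ac2O (excess), pyridine, DMAP (cat.), CH2Cl2, 0 °C to rt
Reagents that add atoms: acetic anhydride, CC(=O)OC(C)=O
Why: DMAP-catalysed O-acetylation of all three phenols; the acetates stabilise the electron-rich iodoarene and are the base-labile masks that the key step needs at the ortho oxygens.

Step 3
Reactants: 4 4-iodophenol; 5 prenyl bromide (1-bromo-3-methylbut-2-ene; first of two equivalents)
Product: 7 4-iodo-2,6-bis(3-methylbut-2-enyl)phenol, via 4-iodo-2-(3-methylbut-2-enyl)phenol 6 (not isolated)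
Conditions: 5 (2.5 equiv in all, in two portions), KOH (2.5 equiv), H2O, rt, Ar; aq. NH4Cl work-up
Reagents that add atoms: prenyl bromide (second equivalent of 5), CC(C)=CCBr
Why: Twofold ortho C-alkylation of a phenoxide in water (aqueous-alkali C-prenylation): hydrogen bonding shields the phenoxide oxygen so the ionising allylic bromide attacks an ortho carbon, and iodine blocks the para position. Monoprenylphenol 6 is re-ionised by the excess KOH and takes the second equivalent of 5 at the remaining ortho carbon; the reaction type is known for para-substituted phenols.

Step 4
Reactants: 7 4-iodo-2,6-bis(3-methylbut-2-enyl)phenol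
Product: 8 4-iodo-2,6-bis(3-methylbut-2-enyl)phenyl acetate
Conditions: Ac2O, pyridine, DMAP (cat.), CH2Cl2, rt
Reagents that add atoms: acetic anhydride, CC(=O)OC(C)=O
Why: DMAP-catalysed O-acetylation of a hindered phenol; it removes the acidic phenol before the alkyne chemistry and keeps ring B from donating strongly into the later ynone.

Step 5
Reactants: 8 4-iodo-2,6-bis(3-methylbut-2-enyl)phenyl acetate; 9 ethynyltrimethylsilane
Product: 10 2,6-bis(3-methylbut-2-enyl)-4-[(trimethylsilyl)ethynyl]phenyl acetate
Conditions: PdCl2(PPh3)2 (cat.), CuI (cat.), Et3N, THF, rt
Reagents that add atoms: none
Why: Sonogashira coupling of an aryl iodide at room temperature; the tertiary amine does not cleave the aryl acetate and the trisubstituted alkenes are inert to the arylpalladium intermediate.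

Step 6
Reactants: 10 2,6-bis(3-methylbut-2-enyl)-4-[(trimethylsilyl)ethynyl]phenyl acetate
Product: 11 4-ethynyl-2,6-bis(3-methylbut-2-enyl)phenyl acetate
Conditions: AgNO3 (cat.), acetone–H2O, rt, dark
Reagents that add atoms: none
Why: Silver-catalysed protiodesilylation of an alkynylsilane: monovalent silver activates the alkyne–silicon bond, water takes the silicon as silanol and the silver acetylide is protonated; the medium is near neutral, so the aryl acetate should survive where basic methanol or fluoride would cleave it.

Step 7
Reactants: 3 2-iodobenzene-1,3,5-triyl triacetate; 11 4-ethynyl-2,6-bis(3-methylbut-2-enyl)phenyl acetate; 12 carbon monoxide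
Product: 16 honyucitrin (5,7-dihydroxy-2-[4-hydroxy-3,5-bis(3-methylbut-2-enyl)phenyl]chromen-4-one), via ynone 13 (not isolated), via enaminone 14 (not isolated), via honyucitrin triacetate 15 (not isolated)
Conditions: PdCl2(PPh3)2 (cat.), dppp (cat.), thiourea (cat.), DBU, Et2NH, CO (1 atm), 40 °C; then N2 purge, K2CO3, MeOH, rt; aq. NH4Cl work-up
Reagents that add atoms: none
Why: Zerovalent palladium, formed from PdCl2(PPh3)2 in the amine, inserts into the C–I bond of 3, carbon monoxide 12 inserts to give an aroylpalladium species, and the acetylide of 11 is transferred and reductively eliminated to give ynone 13, which forms C4a–C4 and C4–C3. Diethylamine adds to the ynone to give enaminone 14 and cleaves an ortho acetate of ring A; the freed phenoxide attacks the amine-bearing carbon and expels diethylamine, which forms O1–C2 and gives flavone triacetate 15. The closest known reaction type is the carbonylative Sonogashira annulation of ortho-iodophenyl acetates with terminal arylacetylenes to flavones under a balloon of carbon monoxide. Ring C closes in the 6-endo mode, as an addition–elimination at the β-carbon of the enaminone; the 5-exo path to an aurone is closed because the amine already occupies the β-carbon and the α-carbon is no longer electrophilic. No stereocenter is formed. Carbonylation must outrun direct alkynylation, which the two ortho acetoxy groups favour by crowding the arylpalladium species and the carbon monoxide atmosphere supports; no regiocontrol is needed because the two ortho oxygens of 3 are equivalent. The trisubstituted prenyl alkenes do not insert into the acylpalladium bond, and the acetate of ring B keeps the alkyne electron-poor enough for amine addition. K2CO3 in methanol then removes the remaining three acetates without touching the acid-sensitive ortho-prenylphenol.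

## Compound list

1 | phloroglucinol (benzene-1,3,5-triol) | Oc1cc(O)cc(O)c1 | starting material
2 | 2-iodobenzene-1,3,5-triol | Oc1cc(O)c(I)c(O)c1 | intermediate
3 | 2-iodobenzene-1,3,5-triyl triacetate | CC(=O)Oc1cc(OC(C)=O)c(I)c(OC(C)=O)c1 | intermediate
4 | 4-iodophenol | Oc1ccc(I)cc1 | starting material
5 | prenyl bromide (1-bromo-3-methylbut-2-ene) | CC(C)=CCBr | starting material
6 | 4-iodo-2-(3-methylbut-2-enyl)phenol | CC(C)=CCc1cc(I)ccc1O | intermediate
7 | 4-iodo-2,6-bis(3-methylbut-2-enyl)phenol | CC(C)=CCc1cc(I)cc(CC=C(C)C)c1O | intermediate
8 | 4-iodo-2,6-bis(3-methylbut-2-enyl)phenyl acetate | CC(C)=CCc1cc(I)cc(CC=C(C)C)c1OC(C)=O | intermediate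
9 | ethynyltrimethylsilane | C#C[Si](C)(C)C | starting material
10 | 2,6-bis(3-methylbut-2-enyl)-4-[(trimethylsilyl)ethynyl]phenyl acetate | CC(C)=CCc1cc(C#C[Si](C)(C)C)cc(CC=C(C)C)c1OC(C)=O | intermediate
11 | 4-ethynyl-2,6-bis(3-methylbut-2-enyl)phenyl acetate | C#Cc1cc(CC=C(C)C)c(OC(C)=O)c(CC=C(C)C)c1 | intermediate
12 | carbon monoxide | [C-]#[O+] | starting material
13 | 2-{3-[4-acetoxy-3,5-bis(3-methylbut-2-enyl)phenyl]prop-2-ynoyl}benzene-1,3,5-triyl triacetate (ynone) | CC(=O)Oc1cc(OC(C)=O)c(C(=O)C#Cc2cc(CC=C(C)C)c(OC(C)=O)c(CC=C(C)C)c2)c(OC(C)=O)c1 | intermediate
14 | 2-{(E)-3-[4-acetoxy-3,5-bis(3-methylbut-2-enyl)phenyl]-3-(diethylamino)prop-2-enoyl}benzene-1,3,5-triyl triacetate (enaminone) | CCN(CC)/C(=C/C(=O)c1c(OC(C)=O)cc(OC(C)=O)cc1OC(C)=O)c1cc(CC=C(C)C)c(OC(C)=O)c(CC=C(C)C)c1 | intermediate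
15 | honyucitrin triacetate (5,7-diacetoxy-2-[4-acetoxy-3,5-bis(3-methylbut-2-enyl)phenyl]chromen-4-one) | CC(C)=CCc1cc(-c2cc(=O)c3c(OC(C)=O)cc(OC(C)=O)cc3o2)cc(CC=C(C)C)c1OC(C)=O | intermediate
16 | honyucitrin (5,7-dihydroxy-2-[4-hydroxy-3,5-bis(3-methylbut-2-enyl)phenyl]chromen-4-one) | CC(C)=CCc1cc(-c2cc(=O)c3c(O)cc(O)cc3o2)cc(CC=C(C)C)c1O | target

## Step count and risks

Total: 7 steps. Longest linear sequence: 5 steps (steps 3, 4, 5, 6 and 7, from 4 to 16); the ring A branch (steps 1 and 2) joins at step 7.

Step 7 (key step). Three processes may divert the material.
- The acetates of 3 may be aminolysed before oxidative addition, leaving an electron-rich iodophenoxide that inserts palladium slowly and loses iodine by protonolysis.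
- Diethylamine may capture the aroylpalladium intermediate (aminocarbonylation) in place of the alkyne.
- The alkyne may couple without uptake of carbon monoxide and then close to a benzofuran.

Fallback: C4 is brought in as a carboxylic acid carbon in place of carbon monoxide. Purchased 2,4,6-trihydroxybenzoic acid F1 is peracetylated (Ac2O, pyridine, 0 °C) to 2,4,6-triacetoxybenzoic acid F2. Oxalyl chloride with catalytic DMF converts this into 2,4,6-triacetoxybenzoyl chloride F3. An acyl Sonogashira coupling of F3 with alkyne 11 (PdCl2(PPh3)2, CuI, Et3N, THF, rt) should give ynone 13, this time isolated. Et2NH and then K2CO3 in MeOH take 13 through 14 and 15 to 16. The fallback sets out from 11 and rejoins the route at 13.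

Step 3. O-alkylation competes with C-alkylation, the sequence may stall after the first prenyl group, a further prenyl group may add at an already substituted ortho carbon to give a dienone, and the product may cyclise to a chroman if the work-up turns acidic. Low throughput is the likely outcome.

Fallback: the prenyl groups are made from allyl groups. 4-Iodophenol 4 is O-allylated (allyl bromide, K2CO3, acetone) to 1-iodo-4-(prop-2-enyloxy)benzene F4. Claisen rearrangement (N,N-diethylaniline, 190 °C) gives 4-iodo-2-(prop-2-enyl)phenol F5. A second round of the same two reactions gives 4-iodo-2-(prop-2-enyl)-1-(prop-2-enyloxy)benzene F6 and then 4-iodo-2,6-di(prop-2-enyl)phenol F7. Twofold cross-metathesis of F7 with excess 2-methylbut-2-ene and the second-generation Grubbs catalyst (H2IMes)(PCy3)Cl2Ru=CHPh in CH2Cl2 should give 7. The fallback sets out from 4 and rejoins at 7.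

Step 1. Iodination may run on to di- and triiodides, and the electron-rich triol and its monoiodide may be oxidised or lose iodine during isolation.

Fallback: halogenation and protection are inverted. Phloroglucinol 1 is peracetylated (Ac2O, pyridine) to benzene-1,3,5-triyl triacetate F8, which is iodinated with N-iodosuccinimide and CF3CO2H in MeCN. The acyloxy groups still direct ortho and para but make the ring far less reactive than the free triol, and the first iodine deactivates it further, so the reaction should stop at 3. The fallback sets out from 1 and rejoins at 3.

Step 6. The aryl acetate may be hydrolysed during desilylation, or the catalyst may be held back as silver acetylide or by the alkenes, so that conversion stalls.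

Fallback: the terminal alkyne is installed without a silyl group. Stille coupling of iodide 8 with tributyl(ethynyl)stannane (Pd(PPh3)4 cat., toluene, 90 °C) transfers the ethynyl group under neutral conditions and gives 11 directly. The fallback sets out from 8 and rejoins at 11; it makes no new compound.

## Further compounds

F1 | step 7 | 2,4,6-trihydroxybenzoic acid (purchased) | O=C(O)c1c(O)cc(O)cc1O
F2 | step 7 | 2,4,6-triacetoxybenzoic acid | CC(=O)Oc1cc(OC(C)=O)c(C(=O)O)c(OC(C)=O)c1
F3 | step 7 | 2,4,6-triacetoxybenzoyl chloride | CC(=O)Oc1cc(OC(C)=O)c(C(=O)Cl)c(OC(C)=O)c1
F4 | step 3 | 1-iodo-4-(prop-2-enyloxy)benzene | C=CCOc1ccc(I)cc1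
F5 | step 3 | 4-iodo-2-(prop-2-enyl)phenol | C=CCc1cc(I)ccc1O
F6 | step 3 | 4-iodo-2-(prop-2-enyl)-1-(prop-2-enyloxy)benzene | C=CCOc1ccc(I)cc1CC=C
F7 | step 3 | 4-iodo-2,6-di(prop-2-enyl)phenol | C=CCc1cc(I)cc(CC=C)c1O
F8 | step 1 | benzene-1,3,5-triyl triacetate | CC(=O)Oc1cc(OC(C)=O)cc(OC(C)=O)c1
F0 | step 6 | none | none
A1 | alternative 1 | 5,7-bis(methoxymethoxy)-2-[4-(methoxymethoxy)-3,5-bis(3-methylbut-2-enyl)phenyl]chromen-4-one | CC(C)=CCc1cc(-c2cc(=O)c3c(OCOC)cc(OCOC)cc3o2)cc(CC=C(C)C)c1OCOC
A2 | alternative 1 | 3,5-bis(methoxymethoxy)-2-[(triphenyl-λ5-phosphanylidene)acetyl]phenyl 4-(methoxymethoxy)-3,5-bis(3-methylbut-2-enyl)benzoate | COCOc1cc(OCOC)c(C(=O)C=P(c2ccccc2)(c2ccccc2)c2ccccc2)c(OC(=O)c2cc(CC=C(C)C)c(OCOC)c(CC=C(C)C)c2)c1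
A3 | alternative 2 | 5,7-dimethoxy-2-[4-(methoxymethoxy)-3,5-bis(3-methylbut-2-enyl)phenyl]chromen-4-one | CC(C)=CCc1cc(-c2cc(=O)c3c(OC)cc(OC)cc3o2)cc(CC=C(C)C)c1OCOC
A4 | alternative 2 | 1-(2-bromo-4,6-dimethoxyphenyl)-3-[4-(methoxymethoxy)-3,5-bis(3-methylbut-2-enyl)phenyl]propane-1,3-dione | COCOc1c(CC=C(C)C)cc(C(=O)CC(=O)c2c(Br)cc(OC)cc2OC)cc1CC=C(C)C
A5 | alternative 3 | honyucitrin triacetate (5,7-diacetoxy-2-[4-acetoxy-3,5-bis(3-methylbut-2-enyl)phenyl]chromen-4-one) | CC(C)=CCc1cc(-c2cc(=O)c3c(OC(C)=O)cc(OC(C)=O)cc3o2)cc(CC=C(C)C)c1OC(C)=O
A6 | alternative 3 | 5,7-diacetoxy-2-[4-acetoxy-3,5-di(prop-2-enyl)phenyl]chromen-4-one | C=CCc1cc(-c2cc(=O)c3c(OC(C)=O)cc(OC(C)=O)cc3o2)cc(CC=C)c1OC(C)=O
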